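**Plan**
Retrosynthesis: first the four phenol O–H bonds are masked as MOM ethers. Ring C is then opened by retro-hydroacylation, which cuts C3–C4 and C2–H. O1–C2 is cut next, and last the bond from C6 to the quaternary side-chain carbon (retro-Claisen).
Enabling feature: C3 is a bare CH2 between the C4 carbonyl, which sits on ring A ortho to O1, and C2, which carries only H, O1 and ring B. Ring C is therefore the hydroacylation adduct of a ring A aldehyde (C4–H) and a 1,1-disubstituted aryl enol ether C2=C3. Neither this alkene nor the C6 side-chain vinyl group has an allylic hydrogen.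
Forward order: rings A and B are bought. The side chain is put on ring A by a Claisen shift in a mirror-symmetric 4-O-prenyl-2,6-dihydroxybenzaldehyde whose para position is blocked by CHO. O7 is then masked, ring B is joined through O1–C2, the alkene is made, and ring C closes last.
Stereochemistry: C2 is the only stereocentre. It is set in the ring closure by the chiral diphosphine on rhodium; the racemic centre of 8 and 9 is erased in step 7.
The C5 hydroxyl is masked for the ring closure, because a free peri phenol would hold rhodium on the side of C4 remote from the alkene. All helpers leave under acid, which avoids base-induced ring opening at O1–C2.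

Key step: step 8

Assumption: one enantiomer of the ligand favours the 2S ketone in step 8. The sense of induction on this substrate class cannot be known in advance, and a calibration run settles which of the two equally available enantiomers is used.

Step 1
Reactants: 1 2,4,6-trihydroxybenzaldehyde; 2 3-methylbut-2-en-1-ol (prenol)
Product: 3 2,6-dihydroxy-4-[(3-methylbut-2-en-1-yl)oxy]benzaldehyde
Conditions: PPh3 (1.05 equiv), DIAD (1.05 equiv), THF, 0 °C to rt
Reagents that add atoms: none
Why: Mitsunobu etherification, in which the C4 hydroxyl (para to CHO, not engaged by the formyl oxygen, the most acidic phenol) is alkylated first, and the redox condensation gives O-alkylation at the primary carbon of 2 without the C-prenylation that allylic halides and base cause with phloroglucinols.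

Step 2
Reactants: 3 2,6-dihydroxy-4-[(3-methylbut-2-en-1-yl)oxy]benzaldehyde
Product: 4 2,4,6-trihydroxy-3-(2-methylbut-3-en-2-yl)benzaldehyde
Conditions: N,N-diethylaniline, 190 °C, sealed vessel, argon
Reagents that add atoms: none
Why: Aromatic Claisen rearrangement ([3,3] shift with allyl inversion), in which the mirror plane of 3 makes both ortho positions equivalent, the formyl group blocks the para position so that no onward Cope shift to a normal prenyl group can occur, and the dienone re-aromatises in the basic solvent.

Step 3
Reactants: 4 2,4,6-trihydroxy-3-(2-methylbut-3-en-2-yl)benzaldehyde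
Product: 5 2,6-dihydroxy-4-(methoxymethoxy)-3-(2-methylbut-3-en-2-yl)benzaldehyde
Conditions: MOMCl (1.05 equiv), K2CO3 (1.1 equiv), acetone, 0 °C to rt
Reagents that add atoms: chloromethyl methyl ether (MOMCl), COCCl
Why: Williamson-type MOM ether formation under acidity control, since one equivalent of weak base ionises only the C4 hydroxyl (vinylogous acid, para to CHO) while the two ortho hydroxyls are held by the formyl oxygen, a selectivity well known for 2,4,6-trihydroxyaryl carbonyl compounds.

Step 4
Reactants: 6 2-chloro-1-(3,4-dihydroxyphenyl)ethan-1-one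
Product: 7 1-[3,4-bis(methoxymethoxy)phenyl]-2-chloroethan-1-one
Conditions: MOMCl (2.5 equiv), iPr2NEt (3 equiv), CH2Cl2, 0 °C to rt
Reagents that add atoms: chloromethyl methyl ether (MOMCl), COCCl
Why: Standard MOM protection of a catechol, in which the very reactive MOMCl with a non-nucleophilic amine at low temperature outruns alkylation of the phenols by the chloroketone.

Step 5
Reactants: 7 1-[3,4-bis(methoxymethoxy)phenyl]-2-chloroethan-1-one
Product: 8 rac-1-[3,4-bis(methoxymethoxy)phenyl]-2-chloroethan-1-ol
Conditions: NaBH4, MeOH, 0 °C; aq NH4Cl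
Reagents that add atoms: none
Why: Borohydride reduction of an α-chloroketone to the chlorohydrin, quenched cold before epoxide closure, with the new stereocentre left racemic on purpose because step 7 erases it.

Step 6
Reactants: 5 2,6-dihydroxy-4-(methoxymethoxy)-3-(2-methylbut-3-en-2-yl)benzaldehyde; 8 rac-1-[3,4-bis(methoxymethoxy)phenyl]-2-chloroethan-1-ol
Product: 9 rac-2-{1-[3,4-bis(methoxymethoxy)phenyl]-2-chloroethoxy}-6-hydroxy-4-(methoxymethoxy)-5-(2-methylbut-3-en-2-yl)benzaldehyde
Conditions: PPh3 (1.2 equiv), DIAD (1.2 equiv), THF, 0 °C to rt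
Reagents that add atoms: none
Why: Mitsunobu etherification of a secondary benzylic alcohol by an acidic salicylaldehyde-type phenol, in which the hydroxyl wedged between the quaternary carbon and CHO is shielded, so that the hydroxyl next to the ring C–H (the future O1) should react, and the configuration is irrelevant.

Step 7
Reactants: 9 rac-2-{1-[3,4-bis(methoxymethoxy)phenyl]-2-chloroethoxy}-6-hydroxy-4-(methoxymethoxy)-5-(2-methylbut-3-en-2-yl)benzaldehyde
Product: 11 2-({1-[3,4-bis(methoxymethoxy)phenyl]ethenyl}oxy)-4,6-bis(methoxymethoxy)-5-(2-methylbut-3-en-2-yl)benzaldehyde, via enol ether phenoxide 10 (not isolated)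
Conditions: KOtBu (2.5 equiv), THF, 0 °C to rt; then MOMCl (2 equiv), 0 °C; aq NaHCO3; Et3N-deactivated silica
Reagents that add atoms: chloromethyl methyl ether (MOMCl), COCCl
Why: E2 dehydrochlorination of a β-chloroalkyl aryl ether, the standard entry to aryl vinyl ethers, is eased here by the benzylic C–H and possible in one direction only, the aldehyde is not enolisable, and the hindered phenoxide that the base forms anyway is capped in the same flask as its MOM ether.

Step 8
Reactants: 11 2-({1-[3,4-bis(methoxymethoxy)phenyl]ethenyl}oxy)-4,6-bis(methoxymethoxy)-5-(2-methylbut-3-en-2-yl)benzaldehyde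
Product: 12 (2S)-2-[3,4-bis(methoxymethoxy)phenyl]-5,7-bis(methoxymethoxy)-6-(2-methylbut-3-en-2-yl)-2,3-dihydro-4H-chromen-4-one
Conditions: [Rh(cod)Cl]2 (2.5 mol %), DTBM-SEGPHOS (5 mol %, antipode chosen for the 2S ketone), NaB[3,5-(CF3)2C6H3]4 (5 mol %), 4 Å molecular sieves, 1,4-dioxane, 60–80 °C
Reagents that add atoms: none
Why: Proposed new method: the cationic diphosphine complex of monovalent rhodium binds the C2=C3 alkene, adds oxidatively into the formyl C4–H bond, inserts the alkene into Rh–H so that hydrogen goes to C2 and rhodium to the unsubstituted C3, and forms C3–C4 by reductive elimination from the seven-membered acyl alkyl rhodacycle of trivalent rhodium. The closest known reaction type is the enantioselective rhodium-catalysed intramolecular alkene hydroacylation of ortho-(2-substituted allyl)benzaldehydes and N-(2-substituted allyl)indole-2-carbaldehydes to six-membered benzo-fused ketones with this catalyst system, and the new element is that the CH2 of those tethers is O1, so that the alkene is an aryl enol ether. Ring C closes in a formal 6-endo-trig mode by a pure isomerisation that delivers the ring, the C4 ketone and the C2–H bond together. C2 is set when hydrogen is delivered to one face of the bound 1,1-disubstituted alkene, and the controlling element is the twofold-symmetric pocket of the bulky diphosphine, which must tell ring B from the O1 tether. Regioselectivity for the six-ring ketone over the 2-aryl-2-methylbenzofuran-3-one is needed and should be secured by the 1,1-disubstitution, since a tertiary C2–Rh bond flanked by ring B and O1 is crowded out of the pocket and insertion is reversible, so that only the primary C3–Rh alkyl goes on to reductive elimination, while β-aryloxy elimination is disfavoured because O1 is endocyclic in the rhodacycle and cannot become syn-coplanar with Rh–C3. Chemoselectivity is also needed: the side-chain vinyl group lies meta to the aldehyde behind a quaternary carbon and cannot reach the metal within the molecule, neither alkene has an allylic hydrogen so that isomerisation cannot drain the substrate, and O1 and the C5 MOM oxygen can stabilise the acyl hydride against decarbonylation.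

Step 9
Reactants: 12 (2S)-2-[3,4-bis(methoxymethoxy)phenyl]-5,7-bis(methoxymethoxy)-6-(2-methylbut-3-en-2-yl)-2,3-dihydro-4H-chromen-4-one
Product: 13 (2S)-2-(3,4-dihydroxyphenyl)-5,7-dihydroxy-6-(2-methylbut-3-en-2-yl)-2,3-dihydro-4H-chromen-4-one
Conditions: HCl (3 M aq)/MeOH, 45 °C; neutral to slightly acidic work-up
Reagents that add atoms: none
Why: Acid-catalysed acetal exchange removes all four MOM groups at once, acid is chosen because flavanones racemise by base-induced retro-oxa-Michael opening at O1–C2, and the monosubstituted side-chain alkene should not be protonated by dilute acid.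

**Compound list**
1 | 2,4,6-trihydroxybenzaldehyde | O=Cc1c(O)cc(O)cc1O | starting material
2 | 3-methylbut-2-en-1-ol | CC(C)=CCO | starting material
3 | 2,6-dihydroxy-4-[(3-methylbut-2-en-1-yl)oxy]benzaldehyde | CC(C)=CCOc1cc(O)c(C=O)c(O)c1 | intermediate
4 | 2,4,6-trihydroxy-3-(2-methylbut-3-en-2-yl)benzaldehyde | C=CC(C)(C)c1c(O)cc(O)c(C=O)c1O | intermediate
5 | 2,6-dihydroxy-4-(methoxymethoxy)-3-(2-methylbut-3-en-2-yl)benzaldehyde | C=CC(C)(C)c1c(OCOC)cc(O)c(C=O)c1O | intermediate
6 | 2-chloro-1-(3,4-dihydroxyphenyl)ethan-1-one | O=C(CCl)c1ccc(O)c(O)c1 | starting material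
7 | 1-[3,4-bis(methoxymethoxy)phenyl]-2-chloroethan-1-one | O=C(CCl)c1ccc(OCOC)c(OCOC)c1 | intermediate
8 | rac-1-[3,4-bis(methoxymethoxy)phenyl]-2-chloroethan-1-ol | OC(CCl)c1ccc(OCOC)c(OCOC)c1 | intermediate
9 | rac-2-{1-[3,4-bis(methoxymethoxy)phenyl]-2-chloroethoxy}-6-hydroxy-4-(methoxymethoxy)-5-(2-methylbut-3-en-2-yl)benzaldehyde | C=CC(C)(C)c1c(OCOC)cc(OC(CCl)c2ccc(OCOC)c(OCOC)c2)c(C=O)c1O | intermediate
10 | 2-({1-[3,4-bis(methoxymethoxy)phenyl]ethenyl}oxy)-6-hydroxy-4-(methoxymethoxy)-5-(2-methylbut-3-en-2-yl)benzaldehyde, present in the flask as its potassium phenoxide | C=CC(C)(C)c1c(OCOC)cc(OC(=C)c2ccc(OCOC)c(OCOC)c2)c(C=O)c1O | intermediate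
11 | 2-({1-[3,4-bis(methoxymethoxy)phenyl]ethenyl}oxy)-4,6-bis(methoxymethoxy)-5-(2-methylbut-3-en-2-yl)benzaldehyde | C=CC(C)(C)c1c(OCOC)cc(OC(=C)c2ccc(OCOC)c(OCOC)c2)c(C=O)c1OCOC | intermediate
12 | (2S)-2-[3,4-bis(methoxymethoxy)phenyl]-5,7-bis(methoxymethoxy)-6-(2-methylbut-3-en-2-yl)-2,3-dihydro-4H-chromen-4-one | C=CC(C)(C)c1c(OCOC)cc2c(c1OCOC)C(=O)C[C@@H](c1ccc(OCOC)c(OCOC)c1)O2 | intermediate
13 | (2S)-2-(3,4-dihydroxyphenyl)-5,7-dihydroxy-6-(2-methylbut-3-en-2-yl)-2,3-dihydro-4H-chromen-4-one | C=CC(C)(C)c1c(O)cc2c(c1O)C(=O)C[C@@H](c1ccc(O)c(O)c1)O2 | target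

Total step count: 9
Longest linear sequence: 7 steps (1, 2, 3, 6, 7, 8, 9)

**Steps most likely to fail**

Step 8.
- Four processes may intervene. The acyl rhodium hydride may decarbonylate. Insertion may run in the opposite sense, because both ring B and O1 favour metal at C2 on electronic grounds. The acid-sensitive enol ether may hydrolyse or close onto the aldehyde in a Lewis-acid manner. Facial selectivity may be low.
- The fallback sets out from 11 and comes back at 12, and separates ring closure from stereocontrol.
- A thiol-catalysed radical hydroacylation is used (tert-dodecanethiol, catalytic; 1,1'-azobis(cyclohexanecarbonitrile); toluene, reflux). The thiyl radical abstracts the formyl hydrogen, and the aroyl radical at C4 adds 6-endo to C3. The benzylic, O1-stabilised C2 radical then takes hydrogen from the thiol, which should give the racemic tetra-MOM flavanone F1.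
- F1 is then resolved kinetically by asymmetric transfer hydrogenation (RhCl[(R,R)-TsDPEN](C5Me5) or its antipode, HCO2H/Et3N, EtOAc, rt). This is a known resolution of racemic flavanones. The catalyst antipode is chosen so that the 2R ketone is reduced to the cis-(2R,4R)-flavan-4-ol F2 and 12 is left behind for chromatographic separation.

Step 2.
- At the temperature of the rearrangement, the free phenols flanking the new side chain may add to it. The side chain may isomerise through the abnormal Claisen pathway, and the unprotected trihydroxybenzaldehyde may degrade.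
- The fallback sets out from 3 and comes back at 5, so it also replaces the site-selective step 3.
- Both chelating phenols are silylated first (TBSCl, imidazole, DMF) to give the bis-silyl ether F3.
- The Claisen shift (N,N-diethylaniline, 190 °C) then unveils a single free hydroxyl in the phenol F4.
- That hydroxyl is capped without any selectivity question (MOMCl, iPr2NEt, CH2Cl2) to give the MOM ether F5. Et3N·3HF in THF removes both silyl groups to give 5.

Step 6.
- The activated, electron-rich benzylic alcohol may ionise and eliminate, or it may alkylate ring A at carbon. The hydrogen-bonded phenol may also react too slowly with the phosphonium intermediate.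
- The fallback sets out from 8 and 5 and comes back at 9, and replaces the redox condensation by a Williamson ether synthesis with a preformed electrophile.
- Compound 8 is converted (MsCl, Et3N, LiCl, CH2Cl2, 0 °C) into the dichloride F6, whose benzylic chloride is far more reactive than the primary one.
- The mono-caesium phenoxide of 5 (Cs2CO3, 1 equiv, DMF, 0 °C) is alkylated at the unhindered oxygen to give 9.

**Further compounds**
F1 | step 8 | rac-2-[3,4-bis(methoxymethoxy)phenyl]-5,7-bis(methoxymethoxy)-6-(2-methylbut-3-en-2-yl)-2,3-dihydro-4H-chromen-4-one | C=CC(C)(C)c1c(OCOC)cc2c(c1OCOC)C(=O)CC(c1ccc(OCOC)c(OCOC)c1)O2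
F2 | step 8 | (2R,4R)-2-[3,4-bis(methoxymethoxy)phenyl]-5,7-bis(methoxymethoxy)-6-(2-methylbut-3-en-2-yl)-3,4-dihydro-2H-chromen-4-ol | C=CC(C)(C)c1c(OCOC)cc2c(c1OCOC)[C@H](O)C[C@H](c1ccc(OCOC)c(OCOC)c1)O2
F3 | step 2 | 2,6-bis[(tert-butyldimethylsilyl)oxy]-4-[(3-methylbut-2-en-1-yl)oxy]benzaldehyde | CC(C)=CCOc1cc(O[Si](C)(C)C(C)(C)C)c(C=O)c(O[Si](C)(C)C(C)(C)C)c1
F4 | step 2 | 2,6-bis[(tert-butyldimethylsilyl)oxy]-4-hydroxy-3-(2-methylbut-3-en-2-yl)benzaldehyde | C=CC(C)(C)c1c(O)cc(O[Si](C)(C)C(C)(C)C)c(C=O)c1O[Si](C)(C)C(C)(C)C
F5 | step 2 | 2,6-bis[(tert-butyldimethylsilyl)oxy]-4-(methoxymethoxy)-3-(2-methylbut-3-en-2-yl)benzaldehyde | C=CC(C)(C)c1c(OCOC)cc(O[Si](C)(C)C(C)(C)C)c(C=O)c1O[Si](C)(C)C(C)(C)C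
F6 | step 6 | rac-4-(1,2-dichloroethyl)-1,2-bis(methoxymethoxy)benzene | ClCC(Cl)c1ccc(OCOC)c(OCOC)c1
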